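Remark (assumption): the SMILES is read as (3R,4S,5R) in the ring and (2R) in the 2-methylbutanoyl group; compounds 2 and 6 and both antipodes of the ligand tBu-box (2,2'-(propane-2,2-diyl)bis[4-tert-butyl-4,5-dihydro-1,3-oxazole]) are taken as purchasable.

## Analysis of the target

- The target has one ring, a cyclohex-1-ene (C1–C6). C1 carries a methyl ester conjugated with C1=C2, C6 is a methylene group, and the three contiguous sp3 carbons carry three different esters: acetate on the allylic C3, propanoate on C4, (2R)-2-methylbutanoate on C5.
- The ring configuration (3R,4S,5R) is that of natural (−)-shikimic acid: O3 and O4 are cis, O4 and O5 are trans. The three ring stereocentres therefore depend on each other.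
- The fourth stereocentre sits outside the ring, α to a carbonyl group. It is independent of the others, can epimerise, and has to be brought in as the pure (R) acid.
- Sensitive points: the three esters on neighbouring oxygens can change places by acyl migration, fastest across the cis pair O3/O4. The γ-acyloxy enoate can lose carboxylic acid toward an aromatic ring under base. The methyl ester rules out any late hydrolysis or methanolysis.
- The skeleton is small. The difficulty is to give each of three similar secondary oxygens its own acyl group in the right absolute configuration.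
- The feature the plan uses is the four-carbon run C2–C3–C4–C5 together with the oxygen on C5. C5–O and the enoate β-carbon C2 lie para across the ring. An oxygen bridge drawn from C5 to C2 turns the ring into a 7-oxabicyclo[2.2.1]heptene: a furan (O, C2–C5) that has taken up an acrylate (C6, C1 and the ester carbon).

## Retrosynthetic reasoning

Atom labels are those of the target throughout.

**11 to 10 (acyl–O4 bond).** The propanoyl group is removed first. In 10, O4 is the only free hydroxyl group, so the last forward step needs no selectivity, only an acylation faster than acetyl migration.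

**10 to 9 to 8 (acetyl–O3 bond).** O3 and O4 are the cis pair and cannot be told apart by reactivity with confidence. Both are tied to one carbon in the cyclic orthoester 9, made from diol 8. The regiochemical question becomes a stereoelectronic one: opening of 9 should leave the ester on the pseudoaxial O3 and the hydroxyl on the equatorial O4.

**8 to 7 (C3–O and C4–O bonds).** Both bonds are cut together, which leaves the C3=C4 double bond of diene 7. The forward syn-dihydroxylation must choose this double bond over the ester-conjugated C1=C2 and add anti to the C5 acyloxy group. One operation then sets C3 and C4 in the cis/trans pattern required, relayed from C5.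

**7 to 5 + 6 (acyl–O5 bond).** Dienol 5 has a single hydroxyl group. The (2R)-acid 6 is attached when no other oxygen exists on the ring, so O5 never has to be distinguished from O3 or O4.

**5 to 4 (reconnection of O5 to C2).** C2 is β to the ester carbonyl and C5–O is para to it, so 5 is the β-elimination product of the oxygen-bridged ester 4. The forward E1cB opening turns the bridge into the C5 hydroxyl and the C1=C2/C3=C4 diene. The only stereocentre kept is C5.

**4 to 3 to 1 + 2 (C1–C2 and C5–C6 bonds).** Ester 4 comes from imide 3 by ester exchange. Imide 3 is the [4+2] adduct of furan 1 and acrylimide 2. This disconnection removes the whole carbocycle and all stereochemistry and leaves two achiral commodity compounds. The forward reaction has to be enantioselective and endo-selective, which a chiral copper Lewis acid that chelates the imide can deliver.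

## Alternatives that were turned down

**Alternative 1: semisynthesis (the textbook route).**
- Disconnection: only the three acyl–O bonds are cut. Ring and ring stereocentres are bought as (−)-shikimic acid A1.
- Forward key step: Fischer esterification and acetonide formation give methyl 3,4-O-isopropylidene shikimate A2. Its lone 5-OH is acylated with 6 to give A3. Acid removal of the acetonide gives 8, then steps 6 and 7.
- Why turned down: it is about one step shorter than the chosen route, so step count is not the reason. Its key step is an O-acylation: it builds no ring bond and sets no stereocentre. O5 is singled out only by a protecting group, whose acidic removal from A3 frees O4 next to the O5 ester, the condition for acyl migration. It reaches only the natural antipode of the ring. The O3/O4 problem is solved no differently from the chosen route.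

**Alternative 2: late dehydration of a quinate.**
- Disconnection: the C1=C2 π bond, traced back to the tertiary alcohol of (−)-quinic acid A4.
- Forward key step: dehydration of the fully acylated methyl quinate A5 across C1–C2.
- Why turned down: C1 of A5 has two β-methylene groups, C2 and C6, each with a hydrogen able to reach the geometry for elimination. Nothing in the triester biases the choice, so 11 would form together with its double-bond isomer A6. A5 also needs the same oxygen differentiation as Alternative 1 plus protection of the tertiary hydroxyl, so it is longer and less selective.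

**Alternative 3: carbohydrate to carbocycle.**
- Disconnection: C1=C2 (olefination) and C1–C6 (alkylation). C1–C5 of D-lyxose A7 become C2–C6 of the target, with O2, O3 and the ring oxygen O4 of the furanose as O3, O4 and O5.
- Forward key step: intramolecular Horner–Wadsworth–Emmons closure of the lactol phosphonate A8, which gives A2.
- Why turned down: the mapping is exact and the furanose ring oxygen emerges as the free O5. But A8 costs about six steps (glycoside, acetonide, activation of C5, phosphonoacetate alkylation, glycoside cleavage) and the product A2 is two steps from A1. O3 and O4 are again locked together in an acetonide.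

Key step: step 1

## Route

Step 1
Reactants: 1 furan; 2 3-acryloyl-1,3-oxazolidin-2-one
Product: 3 3-[(1R,2R,4R)-7-oxabicyclo[2.2.1]hept-5-ene-2-carbonyl]-1,3-oxazolidin-2-one (endo adduct)
Conditions: [Cu((R,R)-tBu-box)](SbF6)2 (5 mol%, from CuCl2, ligand and AgSbF6), 1 in excess, CH2Cl2, −78 °C; recrystallisation
Reagents that add atoms: none
Why: Concerted, asynchronous normal-demand [4+2] cycloaddition: 2 binds to the cationic divalent copper centre through both carbonyl oxygens, which locks the acrylimide s-cis in a distorted square plane, lowers its LUMO and lets furan react at −78 °C. The closest known reaction type is the bis(oxazoline)copper-catalysed enantioselective Diels–Alder reaction of N-acryloyl oxazolidinones with cyclic dienes, furan among them. The step closes the six-membered carbocycle of the target by intermolecular [4+2] ring formation, making C1–C2 and C5–C6 (target numbering) at once and leaving the furan oxygen as a one-atom bridge between C2 and C5. Three stereocentres arise: the two bridgeheads are tied to each other by the suprafacial addition, the carbonyl-bearing carbon is set endo by the kinetic endo preference of the chelated dienophile, and the absolute sense of all three comes from the (R,R) ligand, whose tert-butyl groups shield one α-face of the bound acrylimide. The selectivities needed are enantiofacial and endo/exo; there is no regiochemical question because furan is symmetric. Endo/exo purity is part of enantiopurity here: an exo adduct formed on the same dienophile face has the opposite bridgehead configuration and would end as the enantiomer of 5, so it is removed by recrystallisation and not carried on. The low temperature belongs to the design, since furan adducts cyclorevert easily and equilibration would favour the exo isomer and erase the enantiomeric excess.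

Step 2
Reactants: 3 3-[(1R,2R,4R)-7-oxabicyclo[2.2.1]hept-5-ene-2-carbonyl]-1,3-oxazolidin-2-one
Product: 4 methyl (1R,2R,4R)-7-oxabicyclo[2.2.1]hept-5-ene-2-carboxylate
Conditions: MeOMgBr (from MeMgBr and MeOH, 1.2 equiv), MeOH/CH2Cl2, −20 to 0 °C; aqueous work-up
Reagents that add atoms: bromomagnesium methoxide, C[O-].[Mg+2].[Br-] (made from methanol, CO, and methylmagnesium bromide, C[Mg]Br)
Why: Transesterification of an N-acyl oxazolidinone by a magnesium alkoxide: chelation of magnesium between the two imide carbonyls activates the exocyclic one, and the weakly basic, cold medium should neither open the oxygen bridge nor allow cycloreversion. Epimerisation at C2 would be harmless, because C2 becomes sp2 in step 3 and the bridgeheads are untouched.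

Step 3
Reactants: 4 methyl (1R,2R,4R)-7-oxabicyclo[2.2.1]hept-5-ene-2-carboxylate
Product: 5 methyl (5R)-5-hydroxycyclohexa-1,3-diene-1-carboxylate
Conditions: LiN(SiMe3)2 (1.1 equiv), THF, −78 to 0 °C; AcOH (1.1 equiv), −78 °C
Reagents that add atoms: none
Why: E1cB β-elimination: the ester enolate expels the bridging oxygen from the adjacent bridgehead, a strain-releasing opening that is known for 7-oxanorbornene-2-carboxylates. The remote bridgehead C4 of 4 is not touched and becomes C5 (R) of 5; the cold acidic quench keeps the lithium alkoxide from going on to an aromatic ester by loss of water.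

Step 4
Reactants: 5 methyl (5R)-5-hydroxycyclohexa-1,3-diene-1-carboxylate; 6 (2R)-2-methylbutanoic acid
Product: 7 methyl (5R)-5-{[(2R)-2-methylbutanoyl]oxy}cyclohexa-1,3-diene-1-carboxylate
Conditions: DCC (1.2 equiv), DMAP (0.1 equiv), CH2Cl2, 0 °C to rt
Reagents that add atoms: none
Why: Steglich esterification of the only hydroxyl group in the molecule, so O5 receives its acyl group without any differentiation from O3 and O4, which do not exist yet. The C5–O bond is not broken, so C5 keeps its configuration; catalytic DMAP at 0 °C is chosen to hold back enolisation of the activated acid, the path by which the α-stereocentre of 6 would epimerise.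

Step 5
Reactants: 7 methyl (5R)-5-{[(2R)-2-methylbutanoyl]oxy}cyclohexa-1,3-diene-1-carboxylate
Product: 8 methyl (3R,4R,5R)-3,4-dihydroxy-5-{[(2R)-2-methylbutanoyl]oxy}cyclohex-1-ene-1-carboxylate
Conditions: OsO4 (2 mol%), NMO (1.3 equiv), acetone/H2O, 0 °C
Reagents that add atoms: N-methylmorpholine N-oxide, C[N+]1([O-])CCOCC1; water, O; both oxygens are delivered through osmium tetroxide, O=[Os](=O)(=O)=O
Why: Catalytic Upjohn syn-dihydroxylation: OsO4 takes the electron-richer disubstituted C3=C4 bond and leaves the ester-conjugated C1=C2 bond, as is usual for dienoates. It adds from the face anti to the allylic C5 acyloxy group (the normal preference toward allylic oxygen substituents, known for 5-silyloxy analogues of 7), which sets C3 and C4 cis to each other and C4 trans to C5; the descriptor at C4 reads R here only because of CIP priorities, the geometry is that of the target.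

Step 6
Reactants: 8 methyl (3R,4R,5R)-3,4-dihydroxy-5-{[(2R)-2-methylbutanoyl]oxy}cyclohex-1-ene-1-carboxylate
Product: 10 methyl (3R,4S,5R)-3-(acetyloxy)-4-hydroxy-5-{[(2R)-2-methylbutanoyl]oxy}cyclohex-1-ene-1-carboxylate, via cyclic 3,4-orthoacetate 9 (not isolated)
Conditions: MeC(OMe)3 (1.5 equiv), camphorsulfonic acid (cat.), CH2Cl2, rt; then AcOH/H2O 4:1, 0 °C to rt
Reagents that add atoms: trimethyl orthoacetate, CC(OC)(OC)OC; water, O
Why: Acid-catalysed exchange closes the five-membered cyclic orthoester 9 across the cis pair O3/O4, the only diol present. Mild aqueous acid opens it through the 2-hydroxy-1,3-dioxolane, whose stereoelectronically controlled collapse is known to leave the ester on the axial oxygen of a cis-diol, here the pseudoaxial allylic O3, and the hydroxyl on the equatorial O4; no C–O bond to the ring is broken, so no stereocentre changes.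

Step 7
Reactants: 10 methyl (3R,4S,5R)-3-(acetyloxy)-4-hydroxy-5-{[(2R)-2-methylbutanoyl]oxy}cyclohex-1-ene-1-carboxylate
Product: 11 methyl (3R,4S,5R)-3-(acetyloxy)-5-{[(2R)-2-methylbutanoyl]oxy}-4-(propanoyloxy)cyclohex-1-ene-1-carboxylate
Conditions: (EtCO)2O (1.5 equiv), pyridine, DMAP (5 mol%), CH2Cl2, 0 °C
Reagents that add atoms: propionic anhydride, CCC(=O)OC(=O)CC
Why: DMAP-catalysed acylation of the single remaining hydroxyl group (O4). At 0 °C the acyl transfer should outrun O3-to-O4 acetyl migration, and no stereocentre is involved.

## Compound list

1 | furan | c1ccoc1 | starting material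
2 | 3-acryloyl-1,3-oxazolidin-2-one | C=CC(=O)N1CCOC1=O | starting material
3 | 3-[(1R,2R,4R)-7-oxabicyclo[2.2.1]hept-5-ene-2-carbonyl]-1,3-oxazolidin-2-one | O=C(N1CCOC1=O)[C@@H]2C[C@H]3O[C@@H]2C=C3 | intermediate
4 | methyl (1R,2R,4R)-7-oxabicyclo[2.2.1]hept-5-ene-2-carboxylate | COC(=O)[C@@H]1C[C@H]2O[C@@H]1C=C2 | intermediate
5 | methyl (5R)-5-hydroxycyclohexa-1,3-diene-1-carboxylate | COC(=O)C1=CC=C[C@H](O)C1 | intermediate
6 | (2R)-2-methylbutanoic acid | CC[C@@H](C)C(=O)O | starting material
7 | methyl (5R)-5-{[(2R)-2-methylbutanoyl]oxy}cyclohexa-1,3-diene-1-carboxylate | COC(=O)C1=CC=C[C@H](OC(=O)[C@H](C)CC)C1 | intermediate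
8 | methyl (3R,4R,5R)-3,4-dihydroxy-5-{[(2R)-2-methylbutanoyl]oxy}cyclohex-1-ene-1-carboxylate | O[C@@H]1[C@H](O)C=C(C(=O)OC)C[C@H]1OC(=O)[C@H](C)CC | intermediate
9 | cyclic 3,4-orthoacetate of 8: 2-methoxy-2-methyl-1,3-dioxolane fused cis across C3–C4, both epimers at the orthoester carbon | COC2(C)O[C@@H]1[C@H](O2)C=C(C(=O)OC)C[C@H]1OC(=O)[C@H](C)CC | intermediate (not isolated)
10 | methyl (3R,4S,5R)-3-(acetyloxy)-4-hydroxy-5-{[(2R)-2-methylbutanoyl]oxy}cyclohex-1-ene-1-carboxylate | O[C@@H]1[C@H](OC(C)=O)C=C(C(=O)OC)C[C@H]1OC(=O)[C@H](C)CC | intermediate
11 | methyl (3R,4S,5R)-3-(acetyloxy)-5-{[(2R)-2-methylbutanoyl]oxy}-4-(propanoyloxy)cyclohex-1-ene-1-carboxylate | CCC(=O)O[C@@H]1[C@H](OC(C)=O)C=C(C(=O)OC)C[C@H]1OC(=O)[C@H](C)CC | target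

## Step count and least certain steps

Total: 7 steps. Longest linear sequence: 7 steps (1 and 2 to 11); acid 6 enters at step 4.

**Step 1 (key step).**
- Most likely failure: loss of kinetic control. Cycloreversion and re-addition of the furan adduct would erode the endo preference and the enantiomeric purity together, and incomplete removal of the exo isomer would carry the wrong antipode forward.
- Fallback (classical resolution in place of catalysis), from 1 back to 4: thermal cycloaddition of 1 with acrylic acid (neat, trace of inhibitor, ambient temperature, slow) should give after crystallisation racemic endo-7-oxabicyclo[2.2.1]hept-5-ene-2-carboxylic acid F1. Fractional crystallisation with 1-phenylethylamine should give 1-phenylethanaminium (1R,2R,4R)-7-oxabicyclo[2.2.1]hept-5-ene-2-carboxylate F2; the amine is taken as whichever antipode pairs with the needed acid in the less soluble salt. Dilute acid releases (1R,2R,4R)-7-oxabicyclo[2.2.1]hept-5-ene-2-carboxylic acid F3, and MeI/K2CO3 in DMF gives 4.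

**Step 4.**
- Most likely failure: β-elimination of the new acyloxy group with aromatisation of the cyclohexadiene, triggered by DMAP or on silica, because the diene is one elimination away from a benzene ring. Partial epimerisation of the acyl α-carbon is the second risk.
- Fallback (acyl group introduced only after the diene is gone), from 5 back to 9: dihydroxylation of the free dienol 5 (OsO4 cat., NMO), anti to the hydroxyl group, should give methyl (3R,4S,5R)-3,4,5-trihydroxycyclohex-1-ene-1-carboxylate F4. Trimethyl orthoacetate with acid catalysis should engage the cis pair and give the 3,4-O-(1-methoxyethylidene) orthoester of methyl shikimate F5, with O5 as the only free hydroxyl. Steglich esterification of F5 with 6 gives 9, which is opened as in step 6.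

**Step 6.**
- Most likely failure: collapse of the hemi-orthoester in the unwanted direction, or acid-catalysed acetyl migration from O3 to O4 after the opening. Either happens if the half-chair of the cyclohexene does not hold O3 as clearly axial as a pyranose chair would.
- Fallback (O3 and O4 taken from two different reagents, so no diol is ever differentiated), from 7 back to 10: peracid epoxidation of the C3=C4 bond anti to the C5 acyloxy group (mCPBA, NaHCO3, CH2Cl2, 0 °C) should give methyl 5-{[(2R)-2-methylbutanoyl]oxy}-7-oxabicyclo[4.1.0]hept-2-ene-3-carboxylate with the epoxide oxygen trans to the acyloxy group F6. Opening of this vinyl epoxide with acetic acid under zerovalent palladium catalysis (Pd(PPh3)4 cat., AcOH, THF) should proceed with double inversion at C3, through the allyl complex spanning C1–C3, and attack at the terminus remote from the ester. That places acetate on C3 cis to the hydroxyl on C4, which is 10.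

**Step 7.**
- Most likely failure: base-induced O3-to-O4 acetyl migration competing with propanoyl transfer, which would exchange the positions of acetate and propanoate.
- Fallback (reversed order, so the migration-prone axial ester is installed last), from 8 back to 11: borinic-acid-catalysed regioselective acylation of the cis-diol (2-aminoethyl diphenylborinate cat., propanoyl chloride, iPr2NEt, MeCN) should acylate the equatorial O4 and give methyl (3R,4R,5R)-3-hydroxy-5-{[(2R)-2-methylbutanoyl]oxy}-4-(propanoyloxy)cyclohex-1-ene-1-carboxylate F7. Here the propanoate sits on the thermodynamically preferred oxygen. Acetylation of O3 (Ac2O, pyridine, DMAP, 0 °C) then gives 11.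

## Further compounds

F1 | step 1 | racemic endo-7-oxabicyclo[2.2.1]hept-5-ene-2-carboxylic acid, (1R*,2R*,4R*) | OC(=O)[C@@H]1C[C@H]2O[C@@H]1C=C2.OC(=O)[C@H]1C[C@@H]2O[C@H]1C=C2
F2 | step 1 | 1-phenylethanaminium (1R,2R,4R)-7-oxabicyclo[2.2.1]hept-5-ene-2-carboxylate (one amine antipode, its configuration not encoded in the SMILES) | CC([NH3+])c1ccccc1.[O-]C(=O)[C@@H]1C[C@H]2O[C@@H]1C=C2
F3 | step 1 | (1R,2R,4R)-7-oxabicyclo[2.2.1]hept-5-ene-2-carboxylic acid | OC(=O)[C@@H]1C[C@H]2O[C@@H]1C=C2
F4 | step 4 | methyl (3R,4S,5R)-3,4,5-trihydroxycyclohex-1-ene-1-carboxylate (methyl shikimate) | O[C@@H]1[C@H](O)C=C(C(=O)OC)C[C@H]1O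
F5 | step 4 | methyl shikimate 3,4-O-(1-methoxyethylidene) orthoester, 5-OH free | COC2(C)O[C@@H]1[C@H](O2)C=C(C(=O)OC)C[C@H]1O
F6 | step 6 | methyl 5-{[(2R)-2-methylbutanoyl]oxy}-7-oxabicyclo[4.1.0]hept-2-ene-3-carboxylate, epoxide oxygen trans to the acyloxy group | O1[C@@H]2[C@H]1C=C(C(=O)OC)C[C@H]2OC(=O)[C@H](C)CC
F7 | step 7 | methyl (3R,4R,5R)-3-hydroxy-5-{[(2R)-2-methylbutanoyl]oxy}-4-(propanoyloxy)cyclohex-1-ene-1-carboxylate | CCC(=O)O[C@@H]1[C@H](O)C=C(C(=O)OC)C[C@H]1OC(=O)[C@H](C)CC
A1 | alternative 1 | (−)-shikimic acid, (3R,4S,5R)-3,4,5-trihydroxycyclohex-1-ene-1-carboxylic acid | O[C@@H]1[C@H](O)C=C(C(=O)O)C[C@H]1O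
A2 | alternative 1 | methyl 3,4-O-isopropylidene shikimate | CC2(C)O[C@@H]1[C@H](O2)C=C(C(=O)OC)C[C@H]1O
A3 | alternative 1 | methyl 3,4-O-isopropylidene-5-O-[(2R)-2-methylbutanoyl]shikimate | CC2(C)O[C@@H]1[C@H](O2)C=C(C(=O)OC)C[C@H]1OC(=O)[C@H](C)CC
A4 | alternative 2 | (−)-quinic acid | O[C@@H]1[C@H](O)C[C@@](O)(C(=O)O)C[C@H]1O
A5 | alternative 2 | methyl 3-O-acetyl-5-O-[(2R)-2-methylbutanoyl]-4-O-propanoylquinate | CCC(=O)O[C@@H]1[C@H](OC(C)=O)C[C@@](O)(C(=O)OC)C[C@H]1OC(=O)[C@H](C)CC
A6 | alternative 2 | double-bond isomer of 11 with the alkene between C1 and C6 | CCC(=O)O[C@@H]1[C@H](OC(C)=O)CC(C(=O)OC)=C[C@H]1OC(=O)[C@H](C)CC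
A7 | alternative 3 | D-lyxose | O=C[C@@H](O)[C@@H](O)[C@H](O)CO
A8 | alternative 3 | 5-deoxy-5-C-[(dimethoxyphosphoryl)(methoxycarbonyl)methyl]-2,3-O-isopropylidene-D-lyxofuranose | CC3(C)O[C@@H]1[C@H](O3)C(O)O[C@@H]1CC(C(=O)OC)P(=O)(OC)OC
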